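The route rests on making inner ring B last (B1 bridge CH2, B2 OMe, B3 H, B4 OH, B5 aroyl, B6 OH) on the finished right-hand benzophenone (inner ring C, outer ring D). The B1–B2 edge, where the bridge carbon adjoins the only methoxy carbon, is read as a methyl ynol ether, and B3–B6 with the other two oxygens as a 3-alkoxycyclobutenone. One thermal benzannulation forms B6–B1 and B2–B3, closes ring B and delivers its three oxygens as OMe, OBn and free OH. The precursor is a 1-methoxy-3-arylpropyne whose aryl group is the benzyl-protected C/D ketone. The free B6 phenol then directs ring A to B5.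

Key step: step 15

Labels: inner rings B and C are numbered alike (1 bridge CH2, 2 OMe, 3 H, 4 O, 5 aroyl, 6 O). Outer rings A (left ketone) and D (right ketone) are numbered 1 ketone carbon, 2 methyl, 4 O, 6 O (OH in A, OMe in D).
Assumption: both diaryl ketones carry four ortho substituents and are taken to be inert to NaBH4, lithium methoxyacetylide and EtMgBr under the conditions given; the target has no stereocentre and the two carbinols on the route are racemic.

Step 1
Reactants: 1 2,4-dihydroxy-6-methylbenzaldehyde
Product: 3 4-(benzyloxy)-2-methoxy-6-methylbenzaldehyde (ring D aldehyde), via monobenzyl ether 2 (not isolated)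
Conditions: BnBr (1.0 equiv), K2CO3 (1.1 equiv), DMF, rt; then K2CO3 (2 equiv), MeI (3 equiv), 40 °C
Reagents that add atoms: benzyl bromide BrCc1ccccc1; iodomethane CI
Why: Two Williamson etherifications in one pot: the 4-hydroxyl is free and the more acidic while the 2-hydroxyl is held in a hydrogen bond to the formyl oxygen, so benzyl bromide should take O4 first and the chelated O2 is methylated only once more base, excess MeI and warming are applied.

Step 2
Reactants: 4 phloroglucinol
Product: 5 1,3,5-tris(methoxymethoxy)benzene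
Conditions: MOMCl (3.6 equiv), i-Pr2NEt (4 equiv), CH2Cl2–DMF, 0 °C → rt
Reagents that add atoms: chloromethyl methyl ether COCCl
Why: O-Alkylation with a chloromethyl ether (MOM protection) of three equivalent phenols, chosen because OMOM directs lithiation strongly and can later be removed without touching a benzyl ether.

Step 3
Reactants: 5 1,3,5-tris(methoxymethoxy)benzene; 3 4-(benzyloxy)-2-methoxy-6-methylbenzaldehyde
Product: 7 racemic [4-(benzyloxy)-2-methoxy-6-methylphenyl][2,4,6-tris(methoxymethoxy)phenyl]methanol, via aryllithium 6 (not isolated)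
Conditions: n-BuLi (1.05 equiv), THF, 0 °C; then 3, −78 → 0 °C; H2O
Reagents that add atoms: none
Why: Directed ortho-metalation followed by 1,2-addition of the aryllithium to an aldehyde: the three ring hydrogens of 5 are equivalent and each lies between two OMOM groups, so a single aryllithium forms, and the new carbinol stereocentre is racemic and disappears in step 4.

Step 4
Reactants: 7 racemic diaryl carbinol
Product: 8 [4-(benzyloxy)-2-methoxy-6-methylphenyl][2,4,6-tris(methoxymethoxy)phenyl]methanone
Conditions: Pr4N[RuO4] (5 mol %), N-methylmorpholine N-oxide, 4 Å molecular sieves, CH2Cl2, rt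
Reagents that add atoms: none
Why: Ley–Griffith oxidation of a hindered secondary benzylic alcohol under neutral conditions, so that neither the MOM acetals nor the easily ionised carbinol meets acid.

Step 5
Reactants: 8 tris-MOM benzophenone
Product: 9 [4-(benzyloxy)-2-methoxy-6-methylphenyl](2,4,6-trihydroxyphenyl)methanone
Conditions: HCl (cat.), MeOH, 50 °C
Reagents that add atoms: none
Why: Acid-catalysed acetal exchange (MOM cleavage) with methanol, under which aryl benzyl and methyl ethers and the hindered ketone are stable.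

Step 6
Reactants: 9 trihydroxybenzophenone
Product: 10 [4-(benzyloxy)-2-methoxy-6-methylphenyl](2,6-dihydroxy-4-methoxyphenyl)methanone
Conditions: Me2SO4 (1.0 equiv), K2CO3 (1.1 equiv), acetone, rt
Reagents that add atoms: dimethyl sulfate COS(=O)(=O)OC
Why: Williamson etherification under substrate control: the hydroxyl para to the ketone is the most acidic and least hindered, whereas both ortho hydroxyls are flanked by the aroyl group and hydrogen-bond to its carbonyl, so one equivalent of a hard methylating agent should give the benzophenone with a mirror-symmetric ring C.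

Step 7
Reactants: 10 symmetric dihydroxy-methoxy benzophenone
Product: 12 3-[4-(benzyloxy)-2-methoxy-6-methylbenzoyl]-2,4-dihydroxy-6-methoxybenzaldehyde, via aryl iminium chloride 11 (not isolated)
Conditions: POCl3 (1.2 equiv), DMF (1.5 equiv), MeCN, 0 °C → rt; then H2O, 40 °C
Reagents that add atoms: N,N-dimethylformamide CN(C)C=O; water O
Why: Vilsmeier–Haack formylation: C1 and C3 of ring C are equivalent by symmetry so only one monoaldehyde can arise, ring C with two free phenols and a methoxy group is far more nucleophilic than ring D, and the first formyl group deactivates the ring towards a second.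

Step 8
Reactants: 12 dihydroxy aldehyde
Product: 13 2,4-bis(benzyloxy)-3-[4-(benzyloxy)-2-methoxy-6-methylbenzoyl]-6-methoxybenzaldehyde
Conditions: BnBr (3 equiv), K2CO3, DMF, 60 °C
Reagents that add atoms: benzyl bromide BrCc1ccccc1
Why: Williamson etherification of the two chelated phenols in a dipolar solvent, which leaves ring C with only methyl and hydrogenolysable benzyl ethers and no acidic hydrogen for the organometallic and ketene chemistry ahead.

Step 9
Reactants: 13 keto aldehyde
Product: 14 [2,6-bis(benzyloxy)-3-(hydroxymethyl)-4-methoxyphenyl][4-(benzyloxy)-2-methoxy-6-methylphenyl]methanone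
Conditions: NaBH4, THF–MeOH, 0 °C
Reagents that add atoms: none
Why: Borohydride reduction that is chemoselective because the diaryl ketone is shielded by four ortho substituents and twisted out of conjugation, while the aldehyde stays accessible.

Step 10
Reactants: 14 benzylic alcohol
Product: 15 [2,6-bis(benzyloxy)-3-(bromomethyl)-4-methoxyphenyl][4-(benzyloxy)-2-methoxy-6-methylphenyl]methanone
Conditions: CBr4, PPh3, CH2Cl2, 0 °C; short plug of neutral alumina, used at once
Reagents that add atoms: tetrabromomethane BrC(Br)(Br)Br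
Why: Appel reaction, chosen because it converts the electron-rich benzylic alcohol into the bromide under neutral conditions and so avoids acid-induced ionisation and Friedel–Crafts self-alkylation.

Step 11
Reactants: 16 trichloroethylene
Product: 18 (E)-1,2-dichloro-1-methoxyethene, via dichloroacetylene 17 (not isolated)
Conditions: KH (1.2 equiv), MeOH (1.2 equiv), THF, 0 °C; then 16, −40 °C → rt; distillation
Reagents that add atoms: methanol CO
Why: Dehydrochlorination to dichloroacetylene followed by anti addition of methanol under methoxide catalysis (net vinylic substitution), a standard entry to 1,2-dichlorovinyl ethers whose alkene geometry is lost in the next step.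

Step 12
Reactants: 18 (E)-1,2-dichloro-1-methoxyethene; 15 benzylic bromide
Product: 21 [2,6-bis(benzyloxy)-4-methoxy-3-(3-methoxyprop-2-yn-1-yl)phenyl][4-(benzyloxy)-2-methoxy-6-methylphenyl]methanone, via chloromethoxyethyne 19 (not isolated), via lithium methoxyacetylide 20 (not isolated)
Conditions: 18 (1.5 equiv), n-BuLi (2.9 equiv), THF, −78 → −40 °C; then DMPU, 15, −78 → −20 °C; pH 7 buffer; Et3N-deactivated silica
Reagents that add atoms: none
Why: Elimination and chlorine–lithium exchange turn 18 into lithium methoxyacetylide free of the amines and alkoxides that would otherwise consume the bromide, and SN2 alkylation of the acetylide at the benzylic carbon follows, the tetra-ortho-substituted ketone being too hindered to compete at low temperature.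

Step 13
Reactants: 22 acetone; 23 ethoxyacetylene
Product: 25 3-ethoxycyclobut-2-en-1-one, via ketene 24 (not isolated)
Conditions: 22 pyrolysed over a glowing Ni–Cr filament (ketene lamp), gas stream passed into 23, CH2Cl2, 0 °C
Reagents that add atoms: none
Why: Thermal (2+2) cycloaddition of ketene with an ynol ether, in which the nucleophilic terminal alkyne carbon attacks the ketene carbonyl carbon so that the ethoxy group ends at C3 of the cyclobutenone.

Step 14
Reactants: 25 3-ethoxycyclobut-2-en-1-one
Product: 26 3-(benzyloxy)cyclobut-2-en-1-one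
Conditions: BnOH (3 equiv), camphorsulfonic acid (5 mol %), toluene, 35 °C, reduced pressure
Reagents that add atoms: benzyl alcohol OCc1ccccc1
Why: Acid-catalysed vinylogous transesterification by addition–elimination at C3, driven by removal of the more volatile ethanol, which installs an oxygen substituent that falls in the final hydrogenolysis.

Step 15
Reactants: 21 1-methoxy-3-arylpropyne; 26 3-(benzyloxy)cyclobut-2-en-1-one
Product: 31 [2,6-bis(benzyloxy)-3-{[4-(benzyloxy)-2-hydroxy-6-methoxyphenyl]methyl}-4-methoxyphenyl][4-(benzyloxy)-2-methoxy-6-methylphenyl]methanone (free B6 phenol; B5 open), via vinylketene 27 (not isolated), via vinylcyclobutenone 28 (not isolated), via dienylketene 29 (not isolated), via cyclohexadienone 30 (not isolated)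
Conditions: 26 (3 equiv, in portions), toluene, sealed tube, dark, 120 °C then 150 °C; then K2CO3, MeOH–THF, rt
Reagents that add atoms: none
Why: Danheiser benzannulation: heat opens 26 in a four-electron electrocyclic step to vinylketene 27, which ynol ether 21 traps in a (2+2) cycloaddition where the electron-rich alkyne carbon bearing the arylmethyl group attacks the ketene carbonyl carbon (B6–B1) and the methoxy-bearing carbon joins the former alpha carbon (B2–B3). Adduct 28 reopens to dienylketene 29, and ring B, the only ring formed, closes by a six-electron disrotatory electrocyclisation between the ketene carbon and the terminal CH2 (B6–B5), after which dienone 30 tautomerises to phenol 31. The closest known reaction type is the union of alkyl- or aryl-substituted cyclobutenones with alkoxyalkynes to give resorcinol monoethers; the alkoxy donor on 26 stabilises the four-membered ring, hence the higher temperature. No stereocentre is created, since that of 28 is lost on ring opening. The one selectivity needed is the orientation of the (2+2) step, which the oxygen lone pair of the ynol ether fixes by polarising the triple bond. A methyl ynol ether cannot shed an alkene by a retro-ene path, activation is thermal and in the dark because the benzophenone unit of 21 would abstract hydrogen from its ortho benzyloxy groups under light, and the basic methanolysis returns any 31 that excess 27 has acylated on oxygen.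

Step 16
Reactants: 1 2,4-dihydroxy-6-methylbenzaldehyde
Product: 32 2,4-bis(benzyloxy)-6-methylbenzaldehyde (ring A aldehyde)
Conditions: BnBr (2.5 equiv), K2CO3, DMF, 60 °C
Reagents that add atoms: benzyl bromide BrCc1ccccc1
Why: Double Williamson etherification, in which heating in DMF with excess reagent also alkylates the chelated 2-hydroxyl.

Step 17
Reactants: 31 BCD phenol; 32 2,4-bis(benzyloxy)-6-methylbenzaldehyde
Product: 34 racemic B5 carbinol (31 bearing CH(OH)[2,4-bis(benzyloxy)-6-methylphenyl] at B5; B6 OH free), via bromomagnesium phenolate 33 (not isolated)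
Conditions: EtMgBr (1.0 equiv), Et2O, 0 °C; solvent exchanged for toluene; 32 (1.5 equiv), rt → 50 °C; sat. aq NH4Cl, 0 °C
Reagents that add atoms: none
Why: Ortho-specific hydroxyalkylation of a bromomagnesium phenolate: in a non-coordinating solvent magnesium binds the phenolate and aldehyde oxygens and delivers the carbonyl carbon through a six-membered transition state to an ortho carbon, and since B1 is substituted only B5 can react, the new stereocentre being racemic and erased in step 18.

Step 18
Reactants: 34 racemic B5 carbinol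
Product: 35 hexabenzyl diketone (34 with the carbinol oxidised to the A–B ketone; B6 OH free)
Conditions: activated MnO2 (excess), CH2Cl2, rt
Reagents that add atoms: none
Why: Benzylic alcohol oxidation on activated MnO2 under neutral conditions, in which the doubly benzylic carbinol should react faster than the hindered phenol and the product gains a hydrogen bond from the B6 hydroxyl to the new ketone, quinone-type hydride acceptors being avoided because they would attack the electron-rich bridge CH2.

Step 19
Reactants: 35 hexabenzyl diketone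
Product: 36 CNP0596095.0
Conditions: H2 (1 atm), Pd/C (10 wt %), EtOAc–MeOH, rt
Reagents that add atoms: none
Why: Catalytic hydrogenolysis of all six benzyl aryl ethers in one operation, which leaves the three methyl ethers, the diarylmethane bridge and the two hindered, chelated ketones untouched.

Compound list
1 | 2,4-dihydroxy-6-methylbenzaldehyde | Cc1cc(O)cc(O)c1C=O | starting material
2 | 4-(benzyloxy)-2-hydroxy-6-methylbenzaldehyde | Cc1cc(OCc2ccccc2)cc(O)c1C=O | intermediate (not isolated)
3 | 4-(benzyloxy)-2-methoxy-6-methylbenzaldehyde | Cc1cc(OCc2ccccc2)cc(OC)c1C=O | intermediate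
4 | phloroglucinol (benzene-1,3,5-triol) | Oc1cc(O)cc(O)c1 | starting material
5 | 1,3,5-tris(methoxymethoxy)benzene | COCOc1cc(OCOC)cc(OCOC)c1 | intermediate
6 | 2,4,6-tris(methoxymethoxy)phenyllithium | [Li]c1c(OCOC)cc(OCOC)cc1OCOC | intermediate (not isolated)
7 | racemic [4-(benzyloxy)-2-methoxy-6-methylphenyl][2,4,6-tris(methoxymethoxy)phenyl]methanol | OC(c1c(OCOC)cc(OCOC)cc1OCOC)c1c(C)cc(OCc2ccccc2)cc1OC | intermediate
8 | [4-(benzyloxy)-2-methoxy-6-methylphenyl][2,4,6-tris(methoxymethoxy)phenyl]methanone | O=C(c1c(OCOC)cc(OCOC)cc1OCOC)c1c(C)cc(OCc2ccccc2)cc1OC | intermediate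
9 | [4-(benzyloxy)-2-methoxy-6-methylphenyl](2,4,6-trihydroxyphenyl)methanone | O=C(c1c(O)cc(O)cc1O)c1c(C)cc(OCc2ccccc2)cc1OC | intermediate
10 | [4-(benzyloxy)-2-methoxy-6-methylphenyl](2,6-dihydroxy-4-methoxyphenyl)methanone | O=C(c1c(O)cc(OC)cc1O)c1c(C)cc(OCc2ccccc2)cc1OC | intermediate
11 | N,N-dimethyliminium chloride of aldehyde 12 | C[N+](C)=Cc1c(OC)cc(O)c(C(=O)c2c(C)cc(OCc3ccccc3)cc2OC)c1O.[Cl-] | intermediate (not isolated)
12 | 3-[4-(benzyloxy)-2-methoxy-6-methylbenzoyl]-2,4-dihydroxy-6-methoxybenzaldehyde | O=Cc1c(OC)cc(O)c(C(=O)c2c(C)cc(OCc3ccccc3)cc2OC)c1O | intermediate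
13 | 2,4-bis(benzyloxy)-3-[4-(benzyloxy)-2-methoxy-6-methylbenzoyl]-6-methoxybenzaldehyde | O=Cc1c(OC)cc(OCc3ccccc3)c(C(=O)c2c(C)cc(OCc3ccccc3)cc2OC)c1OCc3ccccc3 | intermediate
14 | [2,6-bis(benzyloxy)-3-(hydroxymethyl)-4-methoxyphenyl][4-(benzyloxy)-2-methoxy-6-methylphenyl]methanone | OCc1c(OC)cc(OCc3ccccc3)c(C(=O)c2c(C)cc(OCc3ccccc3)cc2OC)c1OCc3ccccc3 | intermediate
15 | [2,6-bis(benzyloxy)-3-(bromomethyl)-4-methoxyphenyl][4-(benzyloxy)-2-methoxy-6-methylphenyl]methanone | BrCc1c(OC)cc(OCc3ccccc3)c(C(=O)c2c(C)cc(OCc3ccccc3)cc2OC)c1OCc3ccccc3 | intermediate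
16 | trichloroethylene | ClC=C(Cl)Cl | starting material
17 | dichloroacetylene | ClC#CCl | intermediate (not isolated)
18 | (E)-1,2-dichloro-1-methoxyethene | CO/C(Cl)=C\Cl | intermediate
19 | 1-chloro-2-methoxyethyne | COC#CCl | intermediate (not isolated)
20 | lithium methoxyacetylide | COC#C[Li] | intermediate (not isolated)
21 | [2,6-bis(benzyloxy)-4-methoxy-3-(3-methoxyprop-2-yn-1-yl)phenyl][4-(benzyloxy)-2-methoxy-6-methylphenyl]methanone | COC#CCc1c(OC)cc(OCc3ccccc3)c(C(=O)c2c(C)cc(OCc3ccccc3)cc2OC)c1OCc3ccccc3 | intermediate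
22 | acetone | CC(C)=O | starting material
23 | ethoxyacetylene | CCOC#C | starting material
24 | ketene | C=C=O | intermediate (not isolated)
25 | 3-ethoxycyclobut-2-en-1-one | CCOC1=CC(=O)C1 | intermediate
26 | 3-(benzyloxy)cyclobut-2-en-1-one | O=C1CC(OCc2ccccc2)=C1 | intermediate
27 | 3-(benzyloxy)buta-1,3-dien-1-one (vinylketene) | O=C=CC(=C)OCc1ccccc1 | intermediate (not isolated)
28 | racemic 4-[1-(benzyloxy)ethenyl]-3-methoxy-2-(right-half arylmethyl)cyclobut-2-en-1-one | C=C(OCc3ccccc3)C1C(=O)C(Cc2c(OC)cc(OCc3ccccc3)c(C(=O)c4c(C)cc(OCc3ccccc3)cc4OC)c2OCc3ccccc3)=C1OC | intermediate (not isolated)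
29 | 5-(benzyloxy)-3-methoxy-2-(right-half arylmethyl)hexa-1,3,5-trien-1-one, ketene and vinyl groups cis on the central alkene | O=C=C(Cc2c(OC)cc(OCc3ccccc3)c(C(=O)c4c(C)cc(OCc3ccccc3)cc4OC)c2OCc3ccccc3)/C(OC)=C\C(=C)OCc3ccccc3 | intermediate (not isolated)
30 | 5-(benzyloxy)-3-methoxy-2-(right-half arylmethyl)cyclohexa-2,4-dien-1-one | O=C1CC(OCc3ccccc3)=CC(OC)=C1Cc2c(OC)cc(OCc3ccccc3)c(C(=O)c4c(C)cc(OCc3ccccc3)cc4OC)c2OCc3ccccc3 | intermediate (not isolated)
31 | [2,6-bis(benzyloxy)-3-{[4-(benzyloxy)-2-hydroxy-6-methoxyphenyl]methyl}-4-methoxyphenyl][4-(benzyloxy)-2-methoxy-6-methylphenyl]methanone | Oc1cc(OCc3ccccc3)cc(OC)c1Cc1c(OC)cc(OCc3ccccc3)c(C(=O)c2c(C)cc(OCc3ccccc3)cc2OC)c1OCc3ccccc3 | intermediate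
32 | 2,4-bis(benzyloxy)-6-methylbenzaldehyde | Cc1cc(OCc2ccccc2)cc(OCc2ccccc2)c1C=O | intermediate
33 | bromomagnesium phenolate of 31 | Br[Mg]Oc1cc(OCc3ccccc3)cc(OC)c1Cc1c(OC)cc(OCc3ccccc3)c(C(=O)c2c(C)cc(OCc3ccccc3)cc2OC)c1OCc3ccccc3 | intermediate (not isolated)
34 | racemic carbinol: 31 bearing CH(OH)[2,4-bis(benzyloxy)-6-methylphenyl] at B5 | OC(c1c(C)cc(OCc3ccccc3)cc1OCc3ccccc3)c1c(OCc3ccccc3)cc(OC)c(Cc2c(OC)cc(OCc3ccccc3)c(C(=O)c4c(C)cc(OCc3ccccc3)cc4OC)c2OCc3ccccc3)c1O | intermediate
35 | hexabenzyl diketone: 31 bearing the 2,4-bis(benzyloxy)-6-methylbenzoyl group at B5 | O=C(c1c(C)cc(OCc3ccccc3)cc1OCc3ccccc3)c1c(OCc3ccccc3)cc(OC)c(Cc2c(OC)cc(OCc3ccccc3)c(C(=O)c4c(C)cc(OCc3ccccc3)cc4OC)c2OCc3ccccc3)c1O | intermediate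
36 | CNP0596095.0 | COc1cc(O)c(C(=O)c2c(C)cc(O)cc2O)c(O)c1Cc1c(OC)cc(O)c(C(=O)c2c(C)cc(O)cc2OC)c1O | target

Total step count: 19. Longest linear sequence: 14 steps (step 1 or step 2, then steps 3–10, 12, 15, 17, 18 and 19).

Steps most likely to fail

1. Step 15. The alkoxy-stabilised cyclobutenone may open too slowly. At the temperature then needed, the vinylketene could be lost to self-condensation, or the ynol ether could decay before it is trapped.
   - The fallback gives up the benzannulation and joins two complete halves. It sets out from benzylic alcohol 14, aryllithium 6 and aldehyde 32, and comes back at target 36.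
   - Addition of 6 to 32 gives carbinol F1, and oxidation as in step 4 gives ketone F2.
   - Acidic methanol gives triol F3, and one equivalent of dimethyl sulfate gives monomethyl ether F4. Its ring B is mirror-symmetric, so B1 and B3 are equivalent.
   - Acid-catalysed Friedel–Crafts benzylation of excess F4 with 14 (catalytic Sc(OTf)3, CH2Cl2–MeCN, 0 °C) gives bridged pentabenzyl ether F5. The free-phenol ring B should out-compete the protected ring C as nucleophile.
   - Hydrogenolysis of F5 over Pd/C delivers 36.

2. Step 17. Crowding around both reacting carbons may stall or reverse the addition. The very electron-rich carbinol may also lose water and capture a second phenolate.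
   - The fallback reverses the polarity of the bond formation. It sets out from phenol 31 and comes back at target 36.
   - Magnesium-mediated ortho-formylation (Casnati–Skattebøl reaction; MgCl2, Et3N, paraformaldehyde, MeCN, reflux) can only reach B5 and gives salicylaldehyde F6. Benzylation (BnBr, K2CO3, DMF) gives aldehyde benzyl ether F7.
   - Separately, commercial orcinol is benzylated to orcinol dibenzyl ether F8. This is brominated with NBS para to one benzyloxy group and next to the methyl group, giving aryl bromide F9, which n-BuLi at −78 °C converts into aryllithium F10.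
   - Addition of F10 to F7 gives heptabenzyl carbinol F11, and oxidation as in step 4, now without a free phenol, gives heptabenzyl diketone F12.
   - Hydrogenolysis of F12 over Pd/C gives 36.

3. Step 12. The bromide may ionise and alkylate another molecule, excess base may isomerise the propargylic ynol ether to an allenyl ether, or the acetylide may add to the ketone.
   - The fallback replaces the ionic alkylation by a neutral cross-coupling. It sets out from acetylide 20 and bromide 15, and comes back at alkyne 21.
   - Acetylide 20 is quenched with Bu3SnCl to give tributyl(methoxyethynyl)stannane F13.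
   - F13 is joined to 15 in a Stille coupling (Pd2(dba)3, P(2-furyl)3, THF, rt → 50 °C). Fast oxidative addition of the benzylic bromide to zerovalent palladium takes the place of the SN2 step.

Further compounds
F1 | step 15 | racemic [2,4-bis(benzyloxy)-6-methylphenyl][2,4,6-tris(methoxymethoxy)phenyl]methanol | OC(c1c(OCOC)cc(OCOC)cc1OCOC)c1c(C)cc(OCc2ccccc2)cc1OCc2ccccc2
F2 | step 15 | [2,4-bis(benzyloxy)-6-methylphenyl][2,4,6-tris(methoxymethoxy)phenyl]methanone | O=C(c1c(OCOC)cc(OCOC)cc1OCOC)c1c(C)cc(OCc2ccccc2)cc1OCc2ccccc2
F3 | step 15 | [2,4-bis(benzyloxy)-6-methylphenyl](2,4,6-trihydroxyphenyl)methanone | O=C(c1c(O)cc(O)cc1O)c1c(C)cc(OCc2ccccc2)cc1OCc2ccccc2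
F4 | step 15 | [2,4-bis(benzyloxy)-6-methylphenyl](2,6-dihydroxy-4-methoxyphenyl)methanone | O=C(c1c(O)cc(OC)cc1O)c1c(C)cc(OCc2ccccc2)cc1OCc2ccccc2
F5 | step 15 | bridged pentabenzyl ether (target with A4, A6, C4, C6 and D4 oxygens benzylated) | COc1cc(O)c(C(=O)c2c(C)cc(OCc3ccccc3)cc2OCc3ccccc3)c(O)c1Cc1c(OC)cc(OCc3ccccc3)c(C(=O)c2c(C)cc(OCc3ccccc3)cc2OC)c1OCc3ccccc3
F6 | step 17 | salicylaldehyde: 31 bearing CHO at B5 | O=Cc1c(OCc3ccccc3)cc(OC)c(Cc2c(OC)cc(OCc3ccccc3)c(C(=O)c4c(C)cc(OCc3ccccc3)cc4OC)c2OCc3ccccc3)c1O
F7 | step 17 | B6 benzyl ether of F6 | O=Cc1c(OCc3ccccc3)cc(OC)c(Cc2c(OC)cc(OCc3ccccc3)c(C(=O)c4c(C)cc(OCc3ccccc3)cc4OC)c2OCc3ccccc3)c1OCc3ccccc3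
F8 | step 17 | 1,3-bis(benzyloxy)-5-methylbenzene | Cc1cc(OCc2ccccc2)cc(OCc2ccccc2)c1
F9 | step 17 | 1,5-bis(benzyloxy)-2-bromo-3-methylbenzene | Cc1cc(OCc2ccccc2)cc(OCc2ccccc2)c1Br
F10 | step 17 | 2,4-bis(benzyloxy)-6-methylphenyllithium | Cc1cc(OCc2ccccc2)cc(OCc2ccccc2)c1[Li]
F11 | step 17 | racemic heptabenzyl carbinol (B6 benzyl ether of 34) | OC(c1c(C)cc(OCc3ccccc3)cc1OCc3ccccc3)c1c(OCc3ccccc3)cc(OC)c(Cc2c(OC)cc(OCc3ccccc3)c(C(=O)c4c(C)cc(OCc3ccccc3)cc4OC)c2OCc3ccccc3)c1OCc3ccccc3
F12 | step 17 | heptabenzyl diketone (B6 benzyl ether of 35) | O=C(c1c(C)cc(OCc3ccccc3)cc1OCc3ccccc3)c1c(OCc3ccccc3)cc(OC)c(Cc2c(OC)cc(OCc3ccccc3)c(C(=O)c4c(C)cc(OCc3ccccc3)cc4OC)c2OCc3ccccc3)c1OCc3ccccc3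
F13 | step 12 | tributyl(methoxyethynyl)stannane | CCCC[Sn](CCCC)(CCCC)C#COC
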